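## Analysis of the target

Gambiriin A1 is a (+)-catechin unit (rings A, B and C; flavan numbering O1, C2–C4, C4a, C5–C8, C8a) whose C8 carries an open-chain 1,3-diarylpropan-2-ol arm, made of a diarylmethine carbon bound to C8 and to catechol ring E, a carbinol carbon, and a CH2 bound to phloroglucinol ring D. There are four stereocenters in two pairs: C2 (R) and C3 (S) are trans on ring C, and in the arm the diarylmethine carbon (R) and the carbinol carbon (S) hold ring E and the hydroxyl anti along the extended chain. Ring A lies between the pairs, so neither can pass configuration to the other and each must be set in absolute terms. The eleven hydroxyls (nine phenolic, two secondary) make the free compound prone to oxidation, and the benzylic O1–C2 bond and the doubly benzylic methine are acid-sensitive, so the oxygens are best carried as benzyl ethers that fall in one neutral hydrogenolysis at the end. The hard part is ring A: C8 bears a hindered stereogenic sp3 carbon, and electrophilic substitution on a catechin would neither separate C6 from C8 cleanly nor control the diarylmethine center. The strategy rests on ring A being a pentasubstituted benzene in which every position differs: C8 (arm), C8a (O1), C4a (C4), C5 (O), C6 (H) and C7 (O). A benzannulation that builds this ring from two partners, each bringing a defined set of substituents, places all of them by connectivity and not by directing effects.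

## Retrosynthetic reasoning

**Deprotection.** Target 40 is traced back to the decabenzyl ether 39 and then to its C5 triisopropylsilyl ether 38. Ten O–benzyl bonds and one O–Si bond are cut. This keeps every earlier intermediate non-polar and stable to air. The forward steps must leave the benzylic O1–C2 bond intact, which hydrogenolysis of benzylated flavan-3-ols normally does.

**Ring C.** In 38 the O1–C2 bond is cut, giving the phenol–alcohol 37 and its triethylsilyl ether 36. The cut is made here because a free C8a hydroxyl is exactly what the ring A construction delivers. Closure with inversion also turns the syn (2S,3S) open chain, which chelation-controlled chemistry supplies, into the 2,3-trans flavan. The C5 oxygen stays silylated so that only the C8a phenol can cyclise. The forward reaction must be a clean SN2 displacement at an electron-rich benzylic carbinol.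

**Ring A (key disconnection).** Phenol 36 is cut across C8–C8a, C4a–C8a and C5–C6. Cyclobutenone 22 brings C8a, C6, C7, C8 and the arm; siloxyalkyne 31 brings C4a, C5 and the C4–C3–C2–ring B chain. Each ring substituent arrives attached to its own carbon, both partners are enantiopure, and no stereocenter lies in the ring being formed. The forward step must run two ring openings, a cycloaddition and an electrocyclisation in sequence, with one regiochemical decision.

**Cyclobutenone.** Compound 22 is cut at the two ring bonds formed when ketene 21 adds to an alkoxyacetylene. This leads to acid 14 (through acid chloride 20) and benzyl ethynyl ether 19, itself from benzyl alcohol 15 and trichloroethylene 16. The C7 oxygen thus arrives already benzylated. The forward reaction must generate a monoalkylketene without disturbing the γ-benzyloxy group.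

**Diarylmethine center.** Acid 14 comes from ester 13, which is cut at the bond between the diarylmethine carbon and ring E, giving enoate 9 and Grignard reagent 11, prepared once from aryl bromide 10 and used for both ring E and ring B. The neighbouring benzyloxy-bearing carbon is the only available control element, and conjugate addition to a γ-alkoxy (E)-enoate is the established way to use it for an anti relationship. The ester carbon later becomes C8a.

**Arm carbinol.** Enoate 9 is cut at its C=C bond to aldehyde 8, made from alcohol 7. Compound 7 goes back through 6 and 5 to the bond between the CH2 and ring D, formed from aryllithium 4 (from bromide 2, from 1) and epoxide 3. The carbinol configuration is bought with the epoxide.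

**Siloxyalkyne.** Compound 31 is cut at the alkynyl C–O bond to terminal alkyne 28 (through acetylide 29 and ynolate 30), and 28 to alcohol 27. Compound 27 is cut at the C2–ring B bond to aldehyde 26 and the same Grignard reagent 11; the α-benzyloxy group of 26 sets C2 by chelation. Aldehyde 26 goes back through 25, 24 and 23 to the same epoxide 3 and an acetylide nucleophile, so C3 is also bought with 3.

## Alternatives that were turned down

**Alternative 1: O1–C8a disconnection.**
- Disconnection and key step: the open-chain aryl bromide A2 (bromine on C8a, free (2R) benzylic hydroxyl, all else benzylated) would be closed by intramolecular aryl etherification. The catalyst would be CuI/1,10-phenanthroline/Cs2CO3, or Pd(OAc)2 with a bulky biaryl di-tert-butylphosphine. The product is undeca-O-benzyl gambiriin A1, A1.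
- For: C2 and C3 are made in the open chain and are not touched, so C2 does not depend on an SN2 displacement at an electron-rich benzylic carbon. On this point it is stronger than the Mitsunobu closure chosen here. A1 also needs a single hydrogenolysis, where the chosen route needs three deprotection operations.
- Against: in A2 the bromine sits on a hexasubstituted ring between the C4a methylene and the C8 diarylmethine. Oxidative addition into so electron-rich and hindered a bromide is slow, and a secondary benzylic alkoxide on palladium can undergo β-hydride elimination. The copper variant needs carbonate base at high temperature.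
- Comparison: the alternative only moves the ring closure. How the C8–diarylmethine bond and the ring A pattern of A2 are made with regio- and stereocontrol stays open. The chosen strategy settles that in the same step that produces the C8a oxygen.

**Alternative 2: C3–C4 and O1–C2 disconnection.**
- Disconnection and key step: salicyl alcohol A4 (CH2OH on C4a, free C8a hydroxyl, arm on C8) would lose water to the ortho-quinone methide A6. A6 adds the (E)-styryl pinacol boronate A5 in a [4+2] sense to give the 2,3-trans 3-boryl flavan A3; C–B oxidation with retention would then give the C3 hydroxyl.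
- For: it is the most convergent way to ring C. Two bonds, the ring and the trans relation (from the E-alkene by suprafacial addition) come in one step, and ring B arrives as a simple styrene. In bond economy for ring C it beats the chosen route.
- Against: the absolute configuration at C2/C3 is not controlled. The only stereogenic elements of A6 sit in the arm on C8, remote from and flexibly linked to the planar heterodiene, so both the (2R,3S) and (2S,3R) series should form unless a chiral catalyst for this cycloaddition is developed. The doubly oxygenated quinone methide also dimerises and hydrates easily, and A4 again presupposes ring A with the C8 arm in place.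
- Comparison: the chosen route takes C2 and C3 from an epoxide of fixed configuration and a chelation-controlled addition. It pays with more steps for certainty about configuration.

**Alternative 3: C4–C4a disconnection.**
- Disconnection and key step: in A8, ring A (arm on C8, C4a unsubstituted) is bound through O1 to C2 of an aryl-substituted epoxide. Activation with hexafluoroisopropanol or BF3·OEt2 would let C4a attack the terminal epoxide carbon (6-endo opening), closing ring C and releasing the C3 hydroxyl in deca-O-benzyl gambiriin A1, A7.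
- For: both ring C stereocenters exist before closure and are not involved. Only one position ortho to O1 is free, so the site of attack is unambiguous. Ring A is only tetrasubstituted before the closure, which is easier to reach than the pentasubstituted precursors of the other routes.
- Against: O1–C2 of A8 is an aryl ether of an electron-rich benzylic carbon, and the acid that activates the epoxide can ionise it, with loss of C2 configuration or cleavage. Attack at the internal epoxide carbon (5-exo, dihydrobenzofuran) competes. A8 itself requires etherification of a hindered phenol with a benzylic epoxy alcohol, and the C8–diarylmethine bond is again presupposed.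
- Comparison: the chosen strategy forms C4–C4a without acid, as part of the assembly of ring A, and closes the C–O bond under neutral conditions.

Key step: step 18

Assumption: 1,3,5-tris(benzyloxy)benzene 1 is taken as a catalogue compound (otherwise one benzylation of phloroglucinol triacetate precedes step 1); ring A atoms are named by flavan numbering throughout.

## Route

**Step 1**
Reactants: 1 1,3,5-tris(benzyloxy)benzene
Product: 2 2-bromo-1,3,5-tris(benzyloxy)benzene
Conditions: NBS (1.0 equiv), CH2Cl2, −78 → 0 °C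
Reagents that add atoms: N-bromosuccinimide, O=C1CCC(=O)N1Br
Why: Electrophilic aromatic bromination; the three equivalent ring positions are strongly activated and one equivalent of reagent at low temperature should stop at the monobromide.

**Step 2**
Reactants: 2 2-bromo-1,3,5-tris(benzyloxy)benzene; 3 (S)-trityl glycidyl ether
Product: 5 (S)-1-[2,4,6-tris(benzyloxy)phenyl]-3-(trityloxy)propan-2-ol, via aryllithium 4 (not isolated)
Conditions: n-BuLi, THF, −78 °C; then BF3·OEt2, 3, −78 °C; aq NaHCO3
Reagents that add atoms: none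
Why: Bromine–lithium exchange followed by BF3-promoted SN2 opening of the terminal epoxide at its CH2 carbon; the stereocenter of 3 is not touched and becomes the carbinol carbon of the arm.

**Step 3**
Reactants: 5 (S)-1-[2,4,6-tris(benzyloxy)phenyl]-3-(trityloxy)propan-2-ol
Product: 6 1,3,5-tris(benzyloxy)-2-[(S)-2-(benzyloxy)-3-(trityloxy)propyl]benzene
Conditions: NaH, BnBr, Bu4NI (cat.), THF/DMF, 0 °C → rt
Reagents that add atoms: benzyl bromide, BrCc1ccccc1
Why: Williamson etherification of the secondary alkoxide; a trityl ether cannot migrate under base, which is why it is used in place of a silyl group on the primary oxygen.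

**Step 4**
Reactants: 6 1,3,5-tris(benzyloxy)-2-[(S)-2-(benzyloxy)-3-(trityloxy)propyl]benzene
Product: 7 (S)-2-(benzyloxy)-3-[2,4,6-tris(benzyloxy)phenyl]propan-1-ol
Conditions: TsOH·H2O (cat.), MeOH/CH2Cl2, rt
Reagents that add atoms: none
Why: Acid-catalysed solvolysis of the trityl ether (SN1, the trityl cation is trapped by methanol); benzyl ethers are stable to catalytic sulfonic acid at room temperature.

**Step 5**
Reactants: 7 (S)-2-(benzyloxy)-3-[2,4,6-tris(benzyloxy)phenyl]propan-1-ol
Product: 9 ethyl (S,E)-4-(benzyloxy)-5-[2,4,6-tris(benzyloxy)phenyl]pent-2-enoate, via aldehyde 8 (not isolated)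
Conditions: Dess–Martin periodinane, CH2Cl2, 0 °C → rt; then Ph3P=CHCO2Et (3 equiv), rt
Reagents that add atoms: ethyl (triphenylphosphoranylidene)acetate, CCOC(=O)C=P(c1ccccc1)(c1ccccc1)c1ccccc1
Why: Dess–Martin oxidation and Wittig olefination in one flask, which spares the epimerisable α-benzyloxy aldehyde an isolation; the stabilised ylide should give the (E)-enoate.

**Step 6**
Reactants: 10 4-bromo-1,2-bis(benzyloxy)benzene
Product: 11 [3,4-bis(benzyloxy)phenyl]magnesium bromide, obtained as a titrated THF solution that is divided between steps 7 and 15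
Conditions: Mg turnings, THF, rt → 40 °C; titration
Reagents that add atoms: magnesium, [Mg]
Why: Grignard reagent formation by insertion of magnesium into the aryl C–Br bond; benzyl aryl ethers are inert to the reagent, and one stock solution serves both the ring E and the ring B introduction.

**Step 7**
Reactants: 9 ethyl (S,E)-4-(benzyloxy)-5-[2,4,6-tris(benzyloxy)phenyl]pent-2-enoate; 11 [3,4-bis(benzyloxy)phenyl]magnesium bromide
Product: 13 ethyl (3S,4S)-4-(benzyloxy)-3-[3,4-bis(benzyloxy)phenyl]-5-[2,4,6-tris(benzyloxy)phenyl]pentanoate, via silyl ketene acetal 12 (not isolated)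
Conditions: 11 (2.4 equiv), CuBr·SMe2 (1.2 equiv), THF, −40 °C; Me3SiCl, then 9, −78 → −40 °C; aq NH4Cl
Reagents that add atoms: none
Why: Me3SiCl-accelerated conjugate addition of a diarylcuprate to a γ-alkoxy (E)-enoate; 1,2-induction from the γ-benzyloxy center should give the anti (3S,4S) ester after hydrolysis of the silyl ketene acetal.

**Step 8**
Reactants: 13 ethyl (3S,4S)-4-(benzyloxy)-3-[3,4-bis(benzyloxy)phenyl]-5-[2,4,6-tris(benzyloxy)phenyl]pentanoate
Product: 14 (3S,4S)-4-(benzyloxy)-3-[3,4-bis(benzyloxy)phenyl]-5-[2,4,6-tris(benzyloxy)phenyl]pentanoic acid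
Conditions: LiOH, THF/MeOH/H2O, rt; then 1 M HCl
Reagents that add atoms: lithium hydroxide, [Li+].[OH-]
Why: Ester saponification; both stereocenters are β or γ to the carbonyl and are not epimerisable under these conditions.

**Step 9**
Reactants: 15 benzyl alcohol; 16 trichloroethylene
Product: 19 benzyl ethynyl ether, via dichlorovinyl ether 17 (not isolated), via lithium benzyloxyacetylide 18 (not isolated)
Conditions: KH, THF, 0 °C; 16, −50 °C → rt; n-BuLi (2.2 equiv), −78 → −40 °C; MeOH, −78 °C; used as a cold solution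
Reagents that add atoms: none
Why: One-flask alkoxyacetylene synthesis: addition–elimination of the alkoxide on trichloroethylene gives the dichlorovinyl ether, n-BuLi effects elimination and chlorine–lithium exchange, and methanol protonates the acetylide; the product has no β-hydrogen for retro-ene loss and is kept cold to avoid sigmatropic rearrangement.

**Step 10**
Reactants: 14 (3S,4S)-4-(benzyloxy)-3-[3,4-bis(benzyloxy)phenyl]-5-[2,4,6-tris(benzyloxy)phenyl]pentanoic acid; 19 benzyl ethynyl ether
Product: 22 3-(benzyloxy)-4-{(1S,2S)-2-(benzyloxy)-1-[3,4-bis(benzyloxy)phenyl]-3-[2,4,6-tris(benzyloxy)phenyl]propyl}cyclobut-2-en-1-one (both epimers at ring C4), via acid chloride 20 (not isolated), via ketene 21 (not isolated)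
Conditions: Me2C=C(Cl)NMe2 (Ghosez reagent), CH2Cl2, 0 °C; then 19 (2 equiv), Et3N, 0 °C → rt
Reagents that add atoms: none
Why: Neutral conversion of the acid into its chloride, dehydrochlorination to the monoalkylketene and regioselective [2+2] cycloaddition with an alkoxyacetylene (ketene carbonyl carbon to the unsubstituted alkyne carbon); the new ring stereocenter forms as a mixture and is erased in step 18.

**Step 11**
Reactants: 3 (S)-trityl glycidyl ether
Product: 23 (S)-1-(trityloxy)pent-4-yn-2-ol
Conditions: LiC≡CH·H2NCH2CH2NH2, DMSO/THF, 0 °C → rt; H2O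
Reagents that add atoms: lithium acetylide–ethylenediamine complex, [Li]C#C.NCCN
Why: SN2 opening of the terminal epoxide by lithium acetylide at the CH2 carbon; the configuration of 3 is retained and becomes C3 of the flavan.

**Step 12**
Reactants: 23 (S)-1-(trityloxy)pent-4-yn-2-ol
Product: 24 [(S)-2-(benzyloxy)pent-4-yn-1-yl] trityl ether
Conditions: NaH, BnBr, Bu4NI (cat.), THF, 0 °C → rt
Reagents that add atoms: benzyl bromide, BrCc1ccccc1
Why: Williamson etherification; this places the C3 benzyl ether before C2 exists, so the two oxygens of the later diol never need to be told apart.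

**Step 13**
Reactants: 24 [(S)-2-(benzyloxy)pent-4-yn-1-yl] trityl ether
Product: 25 (S)-2-(benzyloxy)pent-4-yn-1-ol
Conditions: TsOH·H2O (cat.), MeOH/CH2Cl2, rt
Reagents that add atoms: none
Why: Acid-catalysed solvolysis of the trityl ether, as in step 4; alkyne and benzyl ether are inert.

**Step 14**
Reactants: 25 (S)-2-(benzyloxy)pent-4-yn-1-ol
Product: 26 (S)-2-(benzyloxy)pent-4-ynal
Conditions: Dess–Martin periodinane, CH2Cl2, 0 °C; used at once
Reagents that add atoms: none
Why: Dess–Martin oxidation under neutral conditions; the α-benzyloxy aldehyde is not stored, to avoid epimerisation.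

**Step 15**
Reactants: 26 (S)-2-(benzyloxy)pent-4-ynal; 11 [3,4-bis(benzyloxy)phenyl]magnesium bromide
Product: 27 (1S,2S)-2-(benzyloxy)-1-[3,4-bis(benzyloxy)phenyl]pent-4-yn-1-ol
Conditions: 26, MgBr2·OEt2, CH2Cl2, −78 °C; then 11 (THF solution from step 6), −78 °C; aq NH4Cl
Reagents that add atoms: none
Why: Cram-chelate addition of an aryl Grignard reagent to an α-benzyloxy aldehyde: magnesium bridges the carbonyl and ether oxygens and the aryl group enters from the side of the α-hydrogen, which should give the syn (1S,2S) alcohol; addition at −78 °C should outrun deprotonation of the terminal alkyne.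

**Step 16**
Reactants: 27 (1S,2S)-2-(benzyloxy)-1-[3,4-bis(benzyloxy)phenyl]pent-4-yn-1-ol
Product: 28 {[(1S,2S)-2-(benzyloxy)-1-[3,4-bis(benzyloxy)phenyl]pent-4-yn-1-yl]oxy}triethylsilane
Conditions: Et3SiCl, imidazole, DMF, 0 °C → rt
Reagents that add atoms: chlorotriethylsilane, CC[Si](Cl)(CC)CC
Why: Silylation of the secondary alcohol; the triethylsilyl group masks the C2 hydroxyl against ketenes in step 18 and can later be removed by acid without loss of an aryl silyl ether.

**Step 17**
Reactants: 28 {[(1S,2S)-2-(benzyloxy)-1-[3,4-bis(benzyloxy)phenyl]pent-4-yn-1-yl]oxy}triethylsilane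
Product: 31 {[(4S,5S)-4-(benzyloxy)-5-[3,4-bis(benzyloxy)phenyl]-5-(triethylsiloxy)pent-1-yn-1-yl]oxy}triisopropylsilane, via lithium acetylide 29 (not isolated), via lithium ynolate 30 (not isolated)
Conditions: LiN(SiMe3)2, THF, −78 °C; t-BuOOLi (from t-BuOOH and LiN(SiMe3)2), −78 → 0 °C; i-Pr3SiOTf, −78 → 0 °C
Reagents that add atoms: tert-butyl hydroperoxide (as its lithium salt), CC(C)(C)OO; triisopropylsilyl trifluoromethanesulfonate, CC(C)[Si](OS(=O)(=O)C(F)(F)F)(C(C)C)C(C)C
Why: Oxidation of a lithium acetylide to the lithium ynolate by lithium tert-butyl peroxide and O-silylation with a bulky silyl triflate, the standard route from terminal alkynes to triisopropylsilyl ynol ethers; the side-chain centers are not acidic.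

**Step 18**
Reactants: 22 3-(benzyloxy)-4-{(1S,2S)-2-(benzyloxy)-1-[3,4-bis(benzyloxy)phenyl]-3-[2,4,6-tris(benzyloxy)phenyl]propyl}cyclobut-2-en-1-one; 31 {[(4S,5S)-4-(benzyloxy)-5-[3,4-bis(benzyloxy)phenyl]-5-(triethylsiloxy)pent-1-yn-1-yl]oxy}triisopropylsilane
Product: 36 3-(benzyloxy)-2-{(1R,2S)-2-(benzyloxy)-1-[3,4-bis(benzyloxy)phenyl]-3-[2,4,6-tris(benzyloxy)phenyl]propyl}-6-{(2S,3S)-2-(benzyloxy)-3-[3,4-bis(benzyloxy)phenyl]-3-(triethylsiloxy)propyl}-5-(triisopropylsiloxy)phenol, via vinylketene 32 (not isolated), via vinylcyclobutenone 33 (not isolated), via dienylketene 34 (not isolated), via cyclohexadienone 35 (not isolated)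
Conditions: 22, 31 (1.3 equiv), toluene, sealed tube, 80 °C then 110 °C
Reagents that add atoms: none
Why: Thermal conrotatory 4π opening of 22 gives vinylketene 32, whose carbonyl carbon (future C8a) is attacked by the nucleophilic carbon of the ynol ether (future C4a) while the ketene α-carbon (C6) bonds to the silyloxy-bearing carbon (C5), giving vinylcyclobutenone 33 by a regiospecific [2+2] cycloaddition. A second 4π opening gives dienylketene 34, and disrotatory 6π electrocyclisation joins C8a to C8 to give cyclohexadienone 35, which tautomerises to phenol 36. The closest known reaction type is the Danheiser benzannulation of cyclobutenones with siloxyalkynes to resorcinol monosilyl ethers; a 3-alkoxy-4-alkyl cyclobutenone, which extends the pattern to a phloroglucinol, is a less explored partner in the same manifold. The four-membered ring of 33 closes by cycloaddition and ring A by electrocyclisation, so no ionic ring closure is involved. No stereocenter is created: the two ring epimers of 22 converge because that carbon becomes aromatic C8, and the four side-chain centers are not enolisable and lie outside the reacting π system. The step needs regioselectivity only, which the polarity match between the ketene carbonyl carbon and the oxygen-substituted alkyne fixes, so that the free hydroxyl falls on C8a, the silyl ether on C5 and the benzyl ether on C7. The slight excess of 31 should limit acylation of the product phenol by 32.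

**Step 19**
Reactants: 36 ring A phenol with C2 triethylsilyl ether (name as in step 18)
Product: 37 3-(benzyloxy)-2-{(1R,2S)-2-(benzyloxy)-1-[3,4-bis(benzyloxy)phenyl]-3-[2,4,6-tris(benzyloxy)phenyl]propyl}-6-{(2S,3S)-2-(benzyloxy)-3-[3,4-bis(benzyloxy)phenyl]-3-hydroxypropyl}-5-(triisopropylsiloxy)phenol
Conditions: AcOH/THF/H2O (3:1:1), rt
Reagents that add atoms: none
Why: Acid-catalysed hydrolysis of the secondary alkyl triethylsilyl ether at silicon; the aryl triisopropylsilyl ether is much slower under acid and should remain on C5.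

**Step 20**
Reactants: 37 phenol–alcohol (name as in step 19)
Product: 38 (2R,3S)-3,7-bis(benzyloxy)-2-[3,4-bis(benzyloxy)phenyl]-8-{(1R,2S)-2-(benzyloxy)-1-[3,4-bis(benzyloxy)phenyl]-3-[2,4,6-tris(benzyloxy)phenyl]propyl}-5-(triisopropylsiloxy)chromane
Conditions: PPh3, DIAD, THF, 0 °C → rt
Reagents that add atoms: none
Why: Intramolecular Mitsunobu etherification (6-exo-tet): the C8a phenol displaces the activated C2 oxygen with inversion, turning the syn (2S,3S) chain into the 2,3-trans (2R,3S) flavan; the adjacent C3 benzyloxy group disfavours ionisation and the silylated C5 oxygen cannot compete.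

**Step 21**
Reactants: 38 C5 silyl ether of decabenzyl gambiriin A1 (name as in step 20)
Product: 39 (2R,3S)-3,7-bis(benzyloxy)-2-[3,4-bis(benzyloxy)phenyl]-8-{(1R,2S)-2-(benzyloxy)-1-[3,4-bis(benzyloxy)phenyl]-3-[2,4,6-tris(benzyloxy)phenyl]propyl}chroman-5-ol
Conditions: Bu4NF, AcOH (1 equiv), THF, 0 °C
Reagents that add atoms: none
Why: Fluoride cleavage of the aryl silyl ether; the equivalent of acetic acid protonates the liberated phenoxide at once, so that the electron-rich phenol does not stand as its anion.

**Step 22**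
Reactants: 39 decabenzyl ether (name as in step 21)
Product: 40 gambiriin A1, (2R,3S)-2-(3,4-dihydroxyphenyl)-8-[(1R,2S)-1-(3,4-dihydroxyphenyl)-2-hydroxy-3-(2,4,6-trihydroxyphenyl)propyl]chromane-3,5,7-triol
Conditions: H2 (1 atm), Pd(OH)2/C, THF/MeOH, rt; filtration under argon, Sephadex LH-20
Reagents that add atoms: none
Why: Hydrogenolysis of ten benzyl ethers under neutral conditions; the O1–C2 bond and the diarylmethine C–C bonds of benzylated flavan-3-ols normally survive this treatment, and no stereocenter is affected.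

## Compound list

1 | 1,3,5-tris(benzyloxy)benzene | c1c(OCc2ccccc2)cc(OCc2ccccc2)cc1OCc1ccccc1 | starting material
2 | 2-bromo-1,3,5-tris(benzyloxy)benzene | Brc1c(OCc2ccccc2)cc(OCc2ccccc2)cc1OCc1ccccc1 | intermediate
3 | (S)-trityl glycidyl ether | C1O[C@@H]1COC(c2ccccc2)(c2ccccc2)c2ccccc2 | starting material
4 | [2,4,6-tris(benzyloxy)phenyl]lithium | [Li]c1c(OCc2ccccc2)cc(OCc2ccccc2)cc1OCc1ccccc1 | intermediate
5 | (S)-1-[2,4,6-tris(benzyloxy)phenyl]-3-(trityloxy)propan-2-ol | C(c1ccccc1)(c1ccccc1)(c1ccccc1)OC[C@@H](O)Cc1c(OCc2ccccc2)cc(OCc2ccccc2)cc1OCc1ccccc1 | intermediate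
6 | 1,3,5-tris(benzyloxy)-2-[(S)-2-(benzyloxy)-3-(trityloxy)propyl]benzene | C(c1ccccc1)(c1ccccc1)(c1ccccc1)OC[C@@H](OCc1ccccc1)Cc1c(OCc2ccccc2)cc(OCc2ccccc2)cc1OCc1ccccc1 | intermediate
7 | (S)-2-(benzyloxy)-3-[2,4,6-tris(benzyloxy)phenyl]propan-1-ol | OC[C@@H](OCc1ccccc1)Cc1c(OCc2ccccc2)cc(OCc2ccccc2)cc1OCc1ccccc1 | intermediate
8 | (S)-2-(benzyloxy)-3-[2,4,6-tris(benzyloxy)phenyl]propanal | O=C[C@@H](OCc1ccccc1)Cc1c(OCc2ccccc2)cc(OCc2ccccc2)cc1OCc1ccccc1 | intermediate
9 | ethyl (S,E)-4-(benzyloxy)-5-[2,4,6-tris(benzyloxy)phenyl]pent-2-enoate | CCOC(=O)/C=C/[C@@H](OCc1ccccc1)Cc1c(OCc2ccccc2)cc(OCc2ccccc2)cc1OCc1ccccc1 | intermediate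
10 | 4-bromo-1,2-bis(benzyloxy)benzene | Brc1ccc(OCc2ccccc2)c(OCc2ccccc2)c1 | starting material
11 | [3,4-bis(benzyloxy)phenyl]magnesium bromide | Br[Mg]c1ccc(OCc2ccccc2)c(OCc2ccccc2)c1 | intermediate
12 | ethyl trimethylsilyl ketene acetal of ester 13, (3S,4S) | CCOC(O[Si](C)(C)C)=C[C@@H](c1ccc(OCc2ccccc2)c(OCc2ccccc2)c1)[C@@H](OCc1ccccc1)Cc1c(OCc2ccccc2)cc(OCc2ccccc2)cc1OCc1ccccc1 | intermediate
13 | ethyl (3S,4S)-4-(benzyloxy)-3-[3,4-bis(benzyloxy)phenyl]-5-[2,4,6-tris(benzyloxy)phenyl]pentanoate | CCOC(=O)C[C@@H](c1ccc(OCc2ccccc2)c(OCc2ccccc2)c1)[C@@H](OCc1ccccc1)Cc1c(OCc2ccccc2)cc(OCc2ccccc2)cc1OCc1ccccc1 | intermediate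
14 | (3S,4S)-4-(benzyloxy)-3-[3,4-bis(benzyloxy)phenyl]-5-[2,4,6-tris(benzyloxy)phenyl]pentanoic acid | OC(=O)C[C@@H](c1ccc(OCc2ccccc2)c(OCc2ccccc2)c1)[C@@H](OCc1ccccc1)Cc1c(OCc2ccccc2)cc(OCc2ccccc2)cc1OCc1ccccc1 | intermediate
15 | benzyl alcohol | OCc1ccccc1 | starting material
16 | trichloroethylene | ClC=C(Cl)Cl | starting material
17 | benzyl (E)-1,2-dichlorovinyl ether | Cl/C=C(/Cl)OCc1ccccc1 | intermediate
18 | lithium (benzyloxy)acetylide | [Li]C#COCc1ccccc1 | intermediate
19 | benzyl ethynyl ether | C#COCc1ccccc1 | intermediate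
20 | acid chloride of 14, (3S,4S) | ClC(=O)C[C@@H](c1ccc(OCc2ccccc2)c(OCc2ccccc2)c1)[C@@H](OCc1ccccc1)Cc1c(OCc2ccccc2)cc(OCc2ccccc2)cc1OCc1ccccc1 | intermediate
21 | ketene from 20, (3S,4S)-4-(benzyloxy)-3-[3,4-bis(benzyloxy)phenyl]-5-[2,4,6-tris(benzyloxy)phenyl]pent-1-en-1-one | O=C=C[C@@H](c1ccc(OCc2ccccc2)c(OCc2ccccc2)c1)[C@@H](OCc1ccccc1)Cc1c(OCc2ccccc2)cc(OCc2ccccc2)cc1OCc1ccccc1 | intermediate
22 | 3-(benzyloxy)-4-{(1S,2S)-2-(benzyloxy)-1-[3,4-bis(benzyloxy)phenyl]-3-[2,4,6-tris(benzyloxy)phenyl]propyl}cyclobut-2-en-1-one, ring C4 epimers | O=C1C=C(OCc2ccccc2)C1[C@@H](c1ccc(OCc2ccccc2)c(OCc2ccccc2)c1)[C@@H](OCc1ccccc1)Cc1c(OCc2ccccc2)cc(OCc2ccccc2)cc1OCc1ccccc1 | intermediate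
23 | (S)-1-(trityloxy)pent-4-yn-2-ol | C#CC[C@H](O)COC(c1ccccc1)(c1ccccc1)c1ccccc1 | intermediate
24 | [(S)-2-(benzyloxy)pent-4-yn-1-yl] trityl ether | C#CC[C@H](OCc1ccccc1)COC(c1ccccc1)(c1ccccc1)c1ccccc1 | intermediate
25 | (S)-2-(benzyloxy)pent-4-yn-1-ol | C#CC[C@H](OCc1ccccc1)CO | intermediate
26 | (S)-2-(benzyloxy)pent-4-ynal | C#CC[C@H](OCc1ccccc1)C=O | intermediate
27 | (1S,2S)-2-(benzyloxy)-1-[3,4-bis(benzyloxy)phenyl]pent-4-yn-1-ol | C#CC[C@H](OCc1ccccc1)[C@@H](O)c1ccc(OCc2ccccc2)c(OCc2ccccc2)c1 | intermediate
28 | triethylsilyl ether of 27, (1S,2S) | C#CC[C@H](OCc1ccccc1)[C@@H](O[Si](CC)(CC)CC)c1ccc(OCc2ccccc2)c(OCc2ccccc2)c1 | intermediate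
29 | lithium acetylide of 28 | [Li]C#CC[C@H](OCc1ccccc1)[C@@H](O[Si](CC)(CC)CC)c1ccc(OCc2ccccc2)c(OCc2ccccc2)c1 | intermediate
30 | lithium ynolate from 29 | [Li]OC#CC[C@H](OCc1ccccc1)[C@@H](O[Si](CC)(CC)CC)c1ccc(OCc2ccccc2)c(OCc2ccccc2)c1 | intermediate
31 | {[(4S,5S)-4-(benzyloxy)-5-[3,4-bis(benzyloxy)phenyl]-5-(triethylsiloxy)pent-1-yn-1-yl]oxy}triisopropylsilane | CC(C)[Si](C(C)C)(C(C)C)OC#CC[C@H](OCc1ccccc1)[C@@H](O[Si](CC)(CC)CC)c1ccc(OCc2ccccc2)c(OCc2ccccc2)c1 | intermediate
32 | vinylketene, (5S,6S)-3,6-bis(benzyloxy)-5-[3,4-bis(benzyloxy)phenyl]-7-[2,4,6-tris(benzyloxy)phenyl]hepta-1,3-dien-1-one | O=C=CC(OCc1ccccc1)=C[C@@H](c1ccc(OCc2ccccc2)c(OCc2ccccc2)c1)[C@@H](OCc1ccccc1)Cc1c(OCc2ccccc2)cc(OCc2ccccc2)cc1OCc1ccccc1 | intermediate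
33 | [2+2] adduct: cyclobut-2-en-1-one bearing the lower arm on C2, triisopropylsiloxy on C3 and the 1-(benzyloxy)alkenyl chain of the upper arm on C4 | O=C1C(C[C@H](OCc2ccccc2)[C@@H](O[Si](CC)(CC)CC)c2ccc(OCc3ccccc3)c(OCc3ccccc3)c2)=C(O[Si](C(C)C)(C(C)C)C(C)C)C1C(OCc1ccccc1)=C[C@@H](c1ccc(OCc2ccccc2)c(OCc2ccccc2)c1)[C@@H](OCc1ccccc1)Cc1c(OCc2ccccc2)cc(OCc2ccccc2)cc1OCc1ccccc1 | intermediate
34 | dienylketene from ring opening of 33 | O=C=C(C[C@H](OCc1ccccc1)[C@@H](O[Si](CC)(CC)CC)c1ccc(OCc2ccccc2)c(OCc2ccccc2)c1)C(O[Si](C(C)C)(C(C)C)C(C)C)=CC(OCc1ccccc1)=C[C@@H](c1ccc(OCc2ccccc2)c(OCc2ccccc2)c1)[C@@H](OCc1ccccc1)Cc1c(OCc2ccccc2)cc(OCc2ccccc2)cc1OCc1ccccc1 | intermediate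
35 | cyclohexa-2,4-dienone tautomer of 36 | O=C1C(C[C@H](OCc2ccccc2)[C@@H](O[Si](CC)(CC)CC)c2ccc(OCc3ccccc3)c(OCc3ccccc3)c2)=C(O[Si](C(C)C)(C(C)C)C(C)C)C=C(OCc2ccccc2)C1[C@@H](c1ccc(OCc2ccccc2)c(OCc2ccccc2)c1)[C@@H](OCc1ccccc1)Cc1c(OCc2ccccc2)cc(OCc2ccccc2)cc1OCc1ccccc1 | intermediate
36 | ring A phenol: free C8a–OH, C5–OSi(i-Pr)3, C7–OBn, upper arm on C8, lower arm with C2–OSiEt3 on C4a | Oc1c(C[C@H](OCc2ccccc2)[C@@H](O[Si](CC)(CC)CC)c2ccc(OCc3ccccc3)c(OCc3ccccc3)c2)c(O[Si](C(C)C)(C(C)C)C(C)C)cc(OCc2ccccc2)c1[C@@H](c1ccc(OCc2ccccc2)c(OCc2ccccc2)c1)[C@@H](OCc1ccccc1)Cc1c(OCc2ccccc2)cc(OCc2ccccc2)cc1OCc1ccccc1 | intermediate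
37 | phenol–alcohol: 36 with free C2–OH | Oc1c(C[C@H](OCc2ccccc2)[C@@H](O)c2ccc(OCc3ccccc3)c(OCc3ccccc3)c2)c(O[Si](C(C)C)(C(C)C)C(C)C)cc(OCc2ccccc2)c1[C@@H](c1ccc(OCc2ccccc2)c(OCc2ccccc2)c1)[C@@H](OCc1ccccc1)Cc1c(OCc2ccccc2)cc(OCc2ccccc2)cc1OCc1ccccc1 | intermediate
38 | deca-O-benzyl gambiriin A1 C5 triisopropylsilyl ether | c1ccccc1COc1cc(OCc2ccccc2)c(C[C@H](OCc2ccccc2)[C@H](c2ccc(OCc3ccccc3)c(OCc3ccccc3)c2)c2c(OCc3ccccc3)cc(O[Si](C(C)C)(C(C)C)C(C)C)c3c2O[C@H](c2ccc(OCc4ccccc4)c(OCc4ccccc4)c2)[C@@H](OCc2ccccc2)C3)c(OCc2ccccc2)c1 | intermediate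
39 | deca-O-benzyl gambiriin A1 (free C5–OH) | c1ccccc1COc1cc(OCc2ccccc2)c(C[C@H](OCc2ccccc2)[C@H](c2ccc(OCc3ccccc3)c(OCc3ccccc3)c2)c2c(OCc3ccccc3)cc(O)c3c2O[C@H](c2ccc(OCc4ccccc4)c(OCc4ccccc4)c2)[C@@H](OCc2ccccc2)C3)c(OCc2ccccc2)c1 | intermediate
40 | gambiriin A1 | Oc1cc(O)c(C[C@H](O)[C@H](c2ccc(O)c(O)c2)c2c(O)cc(O)c3c2O[C@H](c2ccc(O)c(O)c2)[C@@H](O)C3)c(O)c1 | target

## Step count and least certain steps

Total step count: 22. Longest linear sequence: 13 steps (steps 1–5, 7, 8, 10, 18–22). The siloxyalkyne branch (steps 11–17) has 7 steps; step 6 (the Grignard reagent shared by steps 7 and 15) and step 9 each stand alone.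

**Step 18 (key step).** The vinylogous-ester stabilisation of the 3-benzyloxycyclobutenone may push the first ring opening to temperatures at which ketene intermediates acylate the product phenol or the siloxyalkyne rearranges. The 6π closure onto the carbon carrying the branched arm is also sterically slowed, so 22 could be consumed without clean formation of ring A. The fallback gives up the benzannulation and makes the C8–diarylmethine bond by Friedel–Crafts alkylation of a preformed catechin. It sets out from 7 (oxidised to 8 as in step 5, but isolated) and Grignard reagent 11, and returns to the route at 40. Addition of 11 to 8 in THF at −78 °C should give 1-[3,4-bis(benzyloxy)phenyl]-(2S)-2-(benzyloxy)-3-[2,4,6-tris(benzyloxy)phenyl]propan-1-ol F1 as a carbinol mixture, which does not matter because that carbon is ionised next. Commercial (+)-catechin is benzylated on its four phenols (BnBr, K2CO3, DMF) to 5,7,3',4'-tetra-O-benzyl-(+)-catechin F2. Ionisation of F1 with Me3SiOTf in CH2Cl2 at −78 °C in the presence of excess F2 should alkylate C8 to give deca-O-benzyl gambiriin A1 with free C3 hydroxyl F3. Hydrogenolysis (H2, Pd(OH)2/C) then gives 40. The price is that C8 versus C6 attack and the facial selectivity at the diarylmethine rest on substrate bias only, so isomers would have to be separated.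

**Step 10.** Benzyl ethynyl ether is the least proven component. Its sigmatropic rearrangement and polymerisation can compete with a slow cycloaddition to the hindered ketene 21. Acid chloride 20 can also lose its γ-benzyl group by intramolecular acylation of the ether oxygen if it is kept too long; this is why it is made under neutral conditions at 0 °C. The fallback sets out from 14 and returns at 22. The same ketene generation is run with commercial ethoxyacetylene, a robust partner in this cycloaddition, to give 3-ethoxy-4-{(1S,2S)-2-(benzyloxy)-1-[3,4-bis(benzyloxy)phenyl]-3-[2,4,6-tris(benzyloxy)phenyl]propyl}cyclobut-2-en-1-one F4. The alkoxy group of this vinylogous ester is then exchanged with benzyl alcohol 15 (TsOH cat., toluene, removal of ethanol) to reach 22.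

**Step 7.** Facial selectivity may be poor because the γ-substituent is a bulky arylmethyl group, and 1,2-addition or reduction of the enoate may intervene. The fallback replaces substrate control by catalyst control; it sets out from 9 and 10 and returns at 13. Bromide 10 is converted (n-BuLi, B(Oi-Pr)3, aqueous acid) into [3,4-bis(benzyloxy)phenyl]boronic acid F5. F5 is added to 9 with [RhCl(cod)]2 and a BINAP ligand in dioxane/H2O with KOH, using the ligand antipode whose sense reinforces the anti preference of the substrate.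

**Step 15.** Incomplete chelation, made more likely by the THF that comes with the Grignard solution, would lower the syn selectivity, and the aldehyde may epimerise or the alkyne be deprotonated if the addition is slow. The fallback sets out from the epimer mixture of 27 and returns at 27. Dess–Martin oxidation gives (S)-2-(benzyloxy)-1-[3,4-bis(benzyloxy)phenyl]pent-4-yn-1-one F6. Reduction with the bulky, non-chelating LiBH(s-Bu)3 in THF at −78 °C under Felkin–Anh control should deliver the syn alcohol; an oxazaborolidine-catalysed borane reduction of matching sense is available if the substrate bias is weak.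

**Step 20.** The activated, electron-rich benzylic carbinol may ionise, which erodes the C2 configuration. It may also eliminate towards the enol ether, or the hindered C8a phenol may react slowly. The fallback sets out from 37 and returns at 38 and makes no new compound (F0). The closure is run deliberately through the cation (BF3·OEt2, CH2Cl2, −40 °C); the benzylic cation is trapped by the C8a hydroxyl and the 2,3-trans flavan, with aryl and benzyloxy groups both pseudo-equatorial, should be favoured from either C2 epimer.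

## Further compounds

F1 | step 18 | 1-[3,4-bis(benzyloxy)phenyl]-(2S)-2-(benzyloxy)-3-[2,4,6-tris(benzyloxy)phenyl]propan-1-ol | OC(c1ccc(OCc2ccccc2)c(OCc2ccccc2)c1)[C@@H](OCc1ccccc1)Cc1c(OCc2ccccc2)cc(OCc2ccccc2)cc1OCc1ccccc1
F2 | step 18 | 5,7,3',4'-tetra-O-benzyl-(+)-catechin | O[C@H]1Cc2c(OCc3ccccc3)cc(OCc3ccccc3)cc2O[C@@H]1c1ccc(OCc2ccccc2)c(OCc2ccccc2)c1
F3 | step 18 | deca-O-benzyl gambiriin A1 with free C3 hydroxyl | c1ccccc1COc1cc(OCc2ccccc2)c(C[C@H](OCc2ccccc2)[C@H](c2ccc(OCc3ccccc3)c(OCc3ccccc3)c2)c2c(OCc3ccccc3)cc(OCc3ccccc3)c3c2O[C@H](c2ccc(OCc4ccccc4)c(OCc4ccccc4)c2)[C@@H](O)C3)c(OCc2ccccc2)c1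
F4 | step 10 | 3-ethoxy-4-{(1S,2S)-2-(benzyloxy)-1-[3,4-bis(benzyloxy)phenyl]-3-[2,4,6-tris(benzyloxy)phenyl]propyl}cyclobut-2-en-1-one | O=C1C=C(OCC)C1[C@@H](c1ccc(OCc2ccccc2)c(OCc2ccccc2)c1)[C@@H](OCc1ccccc1)Cc1c(OCc2ccccc2)cc(OCc2ccccc2)cc1OCc1ccccc1
F5 | step 7 | [3,4-bis(benzyloxy)phenyl]boronic acid | OB(O)c1ccc(OCc2ccccc2)c(OCc2ccccc2)c1
F6 | step 15 | (S)-2-(benzyloxy)-1-[3,4-bis(benzyloxy)phenyl]pent-4-yn-1-one | C#CC[C@H](OCc1ccccc1)C(=O)c1ccc(OCc2ccccc2)c(OCc2ccccc2)c1
F0 | step 20 | none | none
A1 | alternative 1 | undeca-O-benzyl gambiriin A1 | c1ccccc1COc1cc(OCc2ccccc2)c(C[C@H](OCc2ccccc2)[C@H](c2ccc(OCc3ccccc3)c(OCc3ccccc3)c2)c2c(OCc3ccccc3)cc(OCc3ccccc3)c3c2O[C@H](c2ccc(OCc4ccccc4)c(OCc4ccccc4)c2)[C@@H](OCc2ccccc2)C3)c(OCc2ccccc2)c1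
A2 | alternative 1 | open-chain C8a bromide with free (2R) benzylic hydroxyl | Brc1c(C[C@H](OCc2ccccc2)[C@H](O)c2ccc(OCc3ccccc3)c(OCc3ccccc3)c2)c(OCc2ccccc2)cc(OCc2ccccc2)c1[C@@H](c1ccc(OCc2ccccc2)c(OCc2ccccc2)c1)[C@@H](OCc1ccccc1)Cc1c(OCc2ccccc2)cc(OCc2ccccc2)cc1OCc1ccccc1
A3 | alternative 2 | 2,3-trans 3-(pinacolboryl) flavan, fully benzylated | c1ccccc1COc1cc(OCc2ccccc2)c(C[C@H](OCc2ccccc2)[C@H](c2ccc(OCc3ccccc3)c(OCc3ccccc3)c2)c2c(OCc3ccccc3)cc(OCc3ccccc3)c3c2O[C@H](c2ccc(OCc4ccccc4)c(OCc4ccccc4)c2)[C@@H](B2OC(C)(C)C(C)(C)O2)C3)c(OCc2ccccc2)c1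
A4 | alternative 2 | ring A salicyl alcohol (CH2OH on C4a, free C8a–OH, arm on C8) | OCc1c(O)c([C@@H](c2ccc(OCc3ccccc3)c(OCc3ccccc3)c2)[C@@H](OCc2ccccc2)Cc2c(OCc3ccccc3)cc(OCc3ccccc3)cc2OCc2ccccc2)c(OCc2ccccc2)cc1OCc1ccccc1
A5 | alternative 2 | (E)-2-[3,4-bis(benzyloxy)styryl]-4,4,5,5-tetramethyl-1,3,2-dioxaborolane | CC1(C)OB(/C=C/c2ccc(OCc3ccccc3)c(OCc3ccccc3)c2)OC1(C)C
A6 | alternative 2 | ortho-quinone methide of ring A (exocyclic CH2 on C4a) | C=C1C(=O)C([C@@H](c2ccc(OCc3ccccc3)c(OCc3ccccc3)c2)[C@@H](OCc2ccccc2)Cc2c(OCc3ccccc3)cc(OCc3ccccc3)cc2OCc2ccccc2)=C(OCc2ccccc2)C=C1OCc1ccccc1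
A7 | alternative 3 | deca-O-benzyl gambiriin A1 with free C3 hydroxyl | c1ccccc1COc1cc(OCc2ccccc2)c(C[C@H](OCc2ccccc2)[C@H](c2ccc(OCc3ccccc3)c(OCc3ccccc3)c2)c2c(OCc3ccccc3)cc(OCc3ccccc3)c3c2O[C@H](c2ccc(OCc4ccccc4)c(OCc4ccccc4)c2)[C@@H](O)C3)c(OCc2ccccc2)c1
A8 | alternative 3 | ring A aryl ether of the ring B epoxy carbinol (O1–C2 in place, C4a free) | c1c(OCc2ccccc2)cc(OCc2ccccc2)c([C@@H](c2ccc(OCc3ccccc3)c(OCc3ccccc3)c2)[C@@H](OCc2ccccc2)Cc2c(OCc3ccccc3)cc(OCc3ccccc3)cc2OCc2ccccc2)c1O[C@H](c1ccc(OCc2ccccc2)c(OCc2ccccc2)c1)[C@@H]1CO1
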